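The furanoid half is traced back to O-silyl loliolide, whose carbocycle (ring B, C1'–C6') is closed last at the C1'–C6' bond. The key step exploits that C6' lies between the quaternary carbons C1' and C5': a tertiary C1' radical, made from a methallyl alkene by iron-hydride hydrogen-atom transfer, adds 6-exo to the β-carbon C6' of a butenolide that already carries C3' and C5', giving the cis-fused lactone in one operation. The precursor is a 5-methyl-5-(2-silyloxy-4-methylpent-4-enyl)butenolide, with C5' taken from (S)-2-methylglycidol and C3' set by methallylboration. Dehydrogenation, C8' alkenylation and two Wittig couplings with a separately made trihydroxy ring A unit complete the carotenoid.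

Key step: step 9

Remark: the polyene is taken as all-E as drawn; carotenoid locants (primed for the furanoid half) are used beside systematic names, and TBS means tert-butyldimethylsilyl.

Step 1
Reactants: 1 (S)-2-methylglycidol; 2 vinylmagnesium bromide
Product: 3 (2R)-2-methylpent-4-ene-1,2-diol
Conditions: 2 (2.5 equiv), CuI (10 mol%), THF, −30 → 0 °C; aq NH4Cl
Reagents that add atoms: none
Why: Copper-catalysed Grignard opening of the 2,2-disubstituted epoxide occurs at the unhindered CH2 terminus, so the quaternary centre (future C5') is carried over untouched, the first equivalent of Grignard only deprotonating the hydroxyl.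

Step 2
Reactants: 3 (2R)-2-methylpent-4-ene-1,2-diol
Product: 4 (4R)-2,2,4-trimethyl-4-(prop-2-en-1-yl)-1,3-dioxolane
Conditions: 2,2-dimethoxypropane, pyridinium p-toluenesulfonate (cat.), CH2Cl2, 25 °C
Reagents that add atoms: 2,2-dimethoxypropane, COC(C)(C)OC
Why: Acid-catalysed transketalisation masks the 1,2-diol as an acetonide that survives ozonolysis, allylboration and silylation.

Step 3
Reactants: 4 (4R)-2,2,4-trimethyl-4-(prop-2-en-1-yl)-1,3-dioxolane
Product: 5 2-[(4R)-2,2,4-trimethyl-1,3-dioxolan-4-yl]acetaldehyde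
Conditions: O3, CH2Cl2, −78 °C; then Me2S, −78 → 25 °C
Reagents that add atoms: ozone, [O-][O+]=O
Why: Ozonolysis with reductive work-up cleaves the terminal alkene to the aldehyde (future C3') without touching the quaternary centre.

Step 4
Reactants: 5 2-[(4R)-2,2,4-trimethyl-1,3-dioxolan-4-yl]acetaldehyde; 6 2-methylallylmagnesium chloride
Product: 9 (2S)-4-methyl-1-[(4R)-2,2,4-trimethyl-1,3-dioxolan-4-yl]pent-4-en-2-ol, via B-methallyl diisopinocampheylborane 7 (not isolated), via O-boryl adduct 8 (not isolated)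
Conditions: (−)-Ipc2BOMe [from (+)-α-pinene], 6, Et2O, −78 → 25 °C; then 5, −78 °C; then NaOH, H2O2, 25 °C
Reagents that add atoms: none
Why: Brown asymmetric methallylboration, in which the (+)-α-pinene-derived reagent adds to the Si face of the aldehyde through a chair six-membered transition state, should set C3' as S under reagent control irrespective of the remote C5' centre.

Step 5
Reactants: 9 (2S)-4-methyl-1-[(4R)-2,2,4-trimethyl-1,3-dioxolan-4-yl]pent-4-en-2-ol
Product: 10 TBS ether of 9
Conditions: TBSCl, imidazole, DMF, 25 °C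
Reagents that add atoms: tert-butyldimethylsilyl chloride, CC(C)(C)[Si](C)(C)Cl
Why: Standard silylation blocks the C3' hydroxyl so that it cannot add in oxa-Michael fashion to the butenolide made later.

Step 6
Reactants: 10 TBS ether of 9
Product: 11 (2R,4S)-4-(tert-butyldimethylsilyloxy)-2,6-dimethylhept-6-ene-1,2-diol
Conditions: AcOH/H2O (4:1), 40 °C
Reagents that add atoms: none
Why: Mild acid hydrolysis removes the terminal acetonide faster than it cleaves the secondary silyl ether or protonates the 1,1-disubstituted alkene.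

Step 7
Reactants: 11 (2R,4S)-4-(tert-butyldimethylsilyloxy)-2,6-dimethylhept-6-ene-1,2-diol
Product: 12 (2R,4S)-4-(tert-butyldimethylsilyloxy)-2-hydroxy-2,6-dimethylhept-6-enal
Conditions: SO3·pyridine, DMSO, i-Pr2NEt, CH2Cl2, 0 °C
Reagents that add atoms: none
Why: Parikh–Doering oxidation converts only the primary alcohol, the tertiary one being inert, and the α-quaternary aldehyde cannot epimerise.

Step 8
Reactants: 12 (2R,4S)-4-(tert-butyldimethylsilyloxy)-2-hydroxy-2,6-dimethylhept-6-enal; 13 methyl bis(2,2,2-trifluoroethyl)phosphonoacetate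
Product: 15 (5R)-5-[(2S)-2-(tert-butyldimethylsilyloxy)-4-methylpent-4-en-1-yl]-5-methylfuran-2(5H)-one, via Z-hydroxy enoate 14 (not isolated)
Conditions: 13, KN(SiMe3)2, 18-crown-6, THF, −78 → 0 °C
Reagents that add atoms: none
Why: Still–Gennari olefination should give the Z-enoate, whose tertiary alkoxide lactonises in the flask to the butenolide, C5' having no α-hydrogen to lose.

Step 9
Reactants: 15 (5R)-5-[(2S)-2-(tert-butyldimethylsilyloxy)-4-methylpent-4-en-1-yl]-5-methylfuran-2(5H)-one
Product: 16 (3aS,6S,7aR)-6-(tert-butyldimethylsilyloxy)-4,4,7a-trimethylhexahydro-1-benzofuran-2(3H)-one (O-TBS 6',7'-dihydrololiolide)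
Conditions: Fe(acac)3 (0.5 equiv), PhSiH3 (3 equiv), EtOH/ethylene glycol (5:1), 0.02 M, 60 °C
Reagents that add atoms: none
Why: An iron hydride formed from Fe(acac)3 and PhSiH3 transfers a hydrogen atom to the terminal carbon of the 1,1-disubstituted alkene, leaving the nucleophilic tertiary radical at C1', which adds to the electron-poor β-carbon C6' of the butenolide; the α-acyl radical at C7' is then reduced by divalent iron and protonated by ethanol. The closest known reaction type is the metal-hydride hydrogen-atom-transfer reductive coupling of an unactivated alkene with an enoate (intramolecular Giese cyclisation). Ring B is closed in the 6-exo-trig mode, the 7-endo alternative at C7' being disfavoured by the polarity of the enoate and by ring size. The new centre C6' should form with hydrogen cis to the C5' methyl, because the tether hangs from C5' and can deliver C1' only to its own face of the planar butenolide, giving the cis-fused bicycle (this centre is removed in step 10). The step needs hydrogen-atom transfer to the electron-rich alkene in preference to the butenolide and cyclisation faster than reduction of the radical; the first is secured by the electron-poor acceptor, the second by the short tether with its quaternary C5' and by high dilution. The C1'–C6' bond joins a quaternary carbon to a carbon flanked by a second quaternary centre, a congestion that an early-transition-state radical addition tolerates.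

Step 10
Reactants: 16 O-TBS 6',7'-dihydrololiolide
Product: 19 (6S,7aR)-6-(tert-butyldimethylsilyloxy)-4,4,7a-trimethyl-5,6,7,7a-tetrahydro-1-benzofuran-2(4H)-one (O-TBS loliolide), via alpha-phenylselanyl lactone 17 (not isolated), via selenoxide 18 (not isolated)
Conditions: LiN(i-Pr)2, THF, −78 °C; PhSeBr, −78 °C; then AcOH, 30% H2O2, 0 → 25 °C
Reagents that add atoms: none
Why: α-Selenenylation of the lactone enolate from the convex face (cis to H-6') followed by syn selenoxide elimination, which can only run toward C6', should install the C6'=C7' double bond and erase the transient C6' centre.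

Step 11
Reactants: 19 O-TBS loliolide
Product: 21 (6S,7aR)-6-(tert-butyldimethylsilyloxy)-4,4,7a-trimethyl-2,4,5,6,7,7a-hexahydro-1-benzofuran-2-yl acetate (both C8' epimers), via diisobutylaluminium lactolate 20 (not isolated)
Conditions: i-Bu2AlH, CH2Cl2, −78 °C; then pyridine, DMAP, Ac2O, −78 → −20 °C
Reagents that add atoms: acetic anhydride, CC(=O)OC(C)=O
Why: Partial reduction of the butenolide and acetylation of the aluminium lactolate in the flask (reductive acetylation) give an ionisable lactol acetate, and the quaternary C5' rules out aromatisation to a furan.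

Step 12
Reactants: 22 ethyl but-2-ynoate; 23 bis(pinacolato)diboron
Product: 24 ethyl (2Z)-3-(4,4,5,5-tetramethyl-1,3,2-dioxaborolan-2-yl)but-2-enoate
Conditions: CuCl (3 mol%), Xantphos (3 mol%), NaOt-Bu (6 mol%), MeOH (2 equiv), THF, 25 °C
Reagents that add atoms: none
Why: Copper-catalysed conjugate borylcupration of the ynoate and protonation of the alkenylcopper (syn addition of boron and hydrogen) should place boron on the methyl-bearing carbon, trans to the ester.

Step 13
Reactants: 24 ethyl (2Z)-3-(pinacolboryl)but-2-enoate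
Product: 26 (2Z)-3-(4,4,5,5-tetramethyl-1,3,2-dioxaborolan-2-yl)but-2-en-1-yl acetate, via diisobutylaluminium alkoxide 25 (not isolated)
Conditions: i-Bu2AlH (2.2 equiv), CH2Cl2, −78 °C; then pyridine, DMAP, Ac2O, −78 → 25 °C
Reagents that add atoms: acetic anhydride, CC(=O)OC(C)=O
Why: Low-temperature 1,2-reduction of the enoate leaves the pinacol boronate intact, and the aluminium alkoxide is acetylated directly (reduction–acylation).

Step 14
Reactants: 26 (2Z)-3-(pinacolboryl)but-2-en-1-yl acetate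
Product: 27 potassium [(2Z)-4-acetoxybut-2-en-2-yl]trifluoroborate
Conditions: KHF2 (aq), MeOH, 25 °C
Reagents that add atoms: potassium hydrogen difluoride, [K+].F[H-]F
Why: Fluoride exchange at boron converts the pinacol ester into the bench-stable alkenyltrifluoroborate with retention of alkene geometry.

Step 15
Reactants: 21 lactol acetate; 27 potassium [(2Z)-4-acetoxybut-2-en-2-yl]trifluoroborate
Product: 28 (2E)-3-[(2R,6S,7aR)-6-(tert-butyldimethylsilyloxy)-4,4,7a-trimethyl-2,4,5,6,7,7a-hexahydro-1-benzofuran-2-yl]but-2-en-1-yl acetate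
Conditions: BF3·OEt2 (2 equiv), CH2Cl2/MeCN, −40 → −10 °C
Reagents that add atoms: none
Why: Lewis-acid-mediated addition of an alkenyltrifluoroborate to a cyclic oxocarbenium ion: BF3 ionises the lactol acetate, and the alkenyl group should be transferred to C8' from the face of C4', anti to the pseudo-axial C5' methyl and the syn-axial C1' methyl, giving 8'R with retention of the alkene geometry, attack at C6' being blocked by its two quaternary neighbours.

Step 16
Reactants: 28 C15 allylic acetate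
Product: 29 (2E)-3-[(2R,6S,7aR)-6-(tert-butyldimethylsilyloxy)-4,4,7a-trimethyl-2,4,5,6,7,7a-hexahydro-1-benzofuran-2-yl]but-2-en-1-ol
Conditions: K2CO3, MeOH, 0 °C
Reagents that add atoms: none
Why: Base-catalysed methanolysis removes the acetate without touching the silyl ether or the acid-sensitive dihydrofuran.

Step 17
Reactants: 29 C15 allylic alcohol
Product: 31 {(2E)-3-[(2R,6S,7aR)-6-(tert-butyldimethylsilyloxy)-4,4,7a-trimethyl-2,4,5,6,7,7a-hexahydro-1-benzofuran-2-yl]but-2-en-1-yl}triphenylphosphonium bromide, via allylic bromide 30 (not isolated)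
Conditions: CBr4, PPh3, 2,6-lutidine, CH2Cl2, −20 °C; then PPh3, MeCN, 25 °C
Reagents that add atoms: triphenylphosphine, c1ccc(cc1)P(c1ccccc1)c1ccccc1; tetrabromomethane, BrC(Br)(Br)Br
Why: Appel bromination of the primary allylic alcohol under buffered conditions and SN2 quaternisation by PPh3 should give the phosphonium salt without ionising the C8'–O bond.

Step 18
Reactants: 32 (4R,6R)-4-hydroxy-2,2,6-trimethylcyclohexanone
Product: 33 (4R,6R)-4-(tert-butyldimethylsilyloxy)-2,2,6-trimethylcyclohexanone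
Conditions: TBSCl, imidazole, DMF, 25 °C
Reagents that add atoms: tert-butyldimethylsilyl chloride, CC(C)(C)[Si](C)(C)Cl
Why: Standard silylation protects the future C3 hydroxyl of ring A.

Step 19
Reactants: 33 (4R,6R)-4-(tert-butyldimethylsilyloxy)-2,2,6-trimethylcyclohexanone
Product: 34 (4R)-4-(tert-butyldimethylsilyloxy)-2,6,6-trimethylcyclohex-1-en-1-yl trifluoromethanesulfonate
Conditions: LiN(i-Pr)2, THF, −78 → 0 °C; then PhNTf2, 0 → 25 °C
Reagents that add atoms: N-phenylbis(trifluoromethanesulfonimide), O=S(=O)(N(c1ccccc1)S(=O)(=O)C(F)(F)F)C(F)(F)F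
Why: Only one α-carbon carries hydrogen, so enolisation is regiospecific and O-triflation gives the tetrasubstituted enol triflate.

Step 20
Reactants: 34 enol triflate
Product: 35 methyl (4R)-4-(tert-butyldimethylsilyloxy)-2,6,6-trimethylcyclohex-1-ene-1-carboxylate
Conditions: Pd(OAc)2 (5 mol%), PPh3 (10 mol%), CO (1 atm), MeOH, Et3N, DMF, 60 °C
Reagents that add atoms: carbon monoxide, [C-]#[O+]; methanol, CO
Why: Palladium-catalysed methoxycarbonylation (oxidative addition to zerovalent palladium, CO insertion, methanolysis) converts the hindered enol triflate into the enoate.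

Step 21
Reactants: 35 methyl ester
Product: 36 [(4R)-4-(tert-butyldimethylsilyloxy)-2,6,6-trimethylcyclohex-1-en-1-yl]methanol
Conditions: i-Bu2AlH (2.5 equiv), CH2Cl2, −78 → 0 °C
Reagents that add atoms: none
Why: Hydride reduction of the conjugated ester gives the allylic alcohol needed for directed epoxidation.

Step 22
Reactants: 36 allylic alcohol
Product: 37 [(1S,4S,6S)-4-(tert-butyldimethylsilyloxy)-2,2,6-trimethyl-7-oxabicyclo[4.1.0]heptan-1-yl]methanol (epoxide oxygen cis to the silyloxy group)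
Conditions: Ti(O-i-Pr)4 (0.3 equiv), L-(+)-diisopropyl tartrate (0.36 equiv), t-BuOOH, 4 Å molecular sieves, CH2Cl2, −20 °C
Reagents that add atoms: tert-butyl hydroperoxide, CC(C)(C)OO
Why: Sharpless asymmetric epoxidation with L-(+)-tartrate should deliver oxygen to the face of the tetrasubstituted alkene syn to the C3 silyloxy group, setting C5 and C6 under reagent control that should override the small opposing substrate bias.

Step 23
Reactants: 37 epoxy alcohol
Product: 38 (1S,2R,4S)-4-(tert-butyldimethylsilyloxy)-1-(hydroxymethyl)-2,6,6-trimethylcyclohexane-1,2-diol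
Conditions: HClO4 (5 mol%), THF/H2O (2:1), 0 °C
Reagents that add atoms: water, O
Why: Acid-catalysed trans-diaxial (Fürst–Plattner) epoxide hydrolysis, in which water should attack the tertiary C5 with inversion because a cation at C6 is disfavoured by its hydroxymethyl group, places the 5-OH trans to both the 6-OH and the C3 oxygen.

Step 24
Reactants: 38 triol
Product: 39 (1R,2R,4S)-4-(tert-butyldimethylsilyloxy)-1,2-dihydroxy-2,6,6-trimethylcyclohexane-1-carbaldehyde
Conditions: SO3·pyridine, DMSO, i-Pr2NEt, CH2Cl2, 0 °C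
Reagents that add atoms: none
Why: Parikh–Doering oxidation converts only the primary alcohol and cannot cleave the vicinal diol.

Step 25
Reactants: 39 dihydroxy aldehyde; 40 ethyl (2E)-4-(diethoxyphosphoryl)-3-methylbut-2-enoate
Product: 41 ethyl (2E,4E)-5-[(1R,2R,4S)-4-(tert-butyldimethylsilyloxy)-1,2-dihydroxy-2,6,6-trimethylcyclohexyl]-3-methylpenta-2,4-dienoate
Conditions: 40 (3 equiv), LiN(SiMe3)2 (3 equiv), THF, −78 °C; then 39, −78 → −20 °C
Reagents that add atoms: none
Why: Horner–Wadsworth–Emmons reaction of the vinylogous phosphonate anion should form the C7=C8 bond E and carry over the 9E geometry of the reagent, with excess anion covering the two free hydroxyls and low temperature avoiding α-ketol rearrangement.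

Step 26
Reactants: 41 dienoate
Product: 42 (2E,4E)-5-[(1R,2R,4S)-4-(tert-butyldimethylsilyloxy)-1,2-dihydroxy-2,6,6-trimethylcyclohexyl]-3-methylpenta-2,4-dien-1-ol
Conditions: i-Bu2AlH (5 equiv), CH2Cl2, −78 °C
Reagents that add atoms: none
Why: Hydride reduction of the dienoate gives the primary dienol.

Step 27
Reactants: 42 dienol
Product: 44 {(2E,4E)-5-[(1R,2R,4S)-4-(tert-butyldimethylsilyloxy)-1,2-dihydroxy-2,6,6-trimethylcyclohexyl]-3-methylpenta-2,4-dien-1-yl}triphenylphosphonium bromide, via dienyl bromide 43 (not isolated)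
Conditions: CBr4, PPh3, 2,6-lutidine, CH2Cl2, −20 °C; then PPh3, MeCN, 0 → 25 °C
Reagents that add atoms: triphenylphosphine, c1ccc(cc1)P(c1ccccc1)c1ccccc1; tetrabromomethane, BrC(Br)(Br)Br
Why: Appel bromination is selective for the primary allylic hydroxyl over the two tertiary ones, and the neutral conditions should avoid ionising the tertiary allylic C6 alcohol before PPh3 displaces the bromide.

Step 28
Reactants: 44 ring A phosphonium bromide; 45 (2E,4E,6E)-2,7-dimethylocta-2,4,6-trienedial
Product: 46 (2E,4E,6E,8E,10E,12E)-13-[(1R,2R,4S)-4-(tert-butyldimethylsilyloxy)-1,2-dihydroxy-2,6,6-trimethylcyclohexyl]-2,7,11-trimethyltrideca-2,4,6,8,10,12-hexaenal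
Conditions: 45 (3 equiv), NaOMe, MeOH/CH2Cl2, 0 → 25 °C; then EtOAc, 60 °C, dark
Reagents that add atoms: none
Why: Wittig reaction of the semi-stabilised ylide with an excess of the symmetrical dialdehyde should give the mono-olefinated C25 aldehyde, and warming isomerises any 11Z isomer to E.

Step 29
Reactants: 31 furanoid phosphonium bromide; 46 C25 aldehyde
Product: 47 3,3'-bis-O-TBS ether of the target
Conditions: NaOMe, MeOH/CH2Cl2, 0 → 25 °C; then EtOAc, 60 °C, dark
Reagents that add atoms: none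
Why: A second Wittig reaction joins the halves at C11'=C12', warming converts the hindered 11'Z isomer into the all-E polyene, and no stereocentre is touched.

Step 30
Reactants: 47 bis-silyl ether
Product: 48 (3S,5R,6R,3'S,5'R,8'R)-5',8'-epoxy-5,6,5',8'-tetrahydro-β,β-carotene-3,5,6,3'-tetrol (target)
Conditions: Bu4NF, AcOH (1:1), THF, 0 → 25 °C
Reagents that add atoms: none
Why: Buffered fluoride cleaves both silyl ethers while avoiding the acid to which the 5,6-diol and the 5',8'-epoxide are sensitive.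

Compound list
1 | (S)-2-methylglycidol, (2S)-(2-methyloxiran-2-yl)methanol | OC[C@@]1(C)CO1 | starting material
2 | vinylmagnesium bromide | C=C[Mg]Br | starting material
3 | (2R)-2-methylpent-4-ene-1,2-diol | C=CC[C@@](C)(O)CO | intermediate
4 | (4R)-2,2,4-trimethyl-4-(prop-2-en-1-yl)-1,3-dioxolane | C=CC[C@]1(C)COC(C)(C)O1 | intermediate
5 | 2-[(4R)-2,2,4-trimethyl-1,3-dioxolan-4-yl]acetaldehyde | O=CC[C@]1(C)COC(C)(C)O1 | intermediate
6 | 2-methylallylmagnesium chloride | CC(=C)C[Mg]Cl | starting material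
7 | B-(2-methylallyl)diisopinocampheylborane from (+)-α-pinene | CC(=C)CB([C@@H]1C[C@@H]2C[C@H]([C@H]1C)C2(C)C)[C@@H]1C[C@@H]2C[C@H]([C@H]1C)C2(C)C | intermediate
8 | O-diisopinocampheylboryl ether of 9 | C=C(C)C[C@H](OB([C@@H]1C[C@@H]2C[C@H]([C@H]1C)C2(C)C)[C@@H]1C[C@@H]2C[C@H]([C@H]1C)C2(C)C)C[C@]1(C)COC(C)(C)O1 | intermediate
9 | (2S)-4-methyl-1-[(4R)-2,2,4-trimethyl-1,3-dioxolan-4-yl]pent-4-en-2-ol | C=C(C)C[C@H](O)C[C@]1(C)COC(C)(C)O1 | intermediate
10 | tert-butyldimethylsilyl ether of 9 | C=C(C)C[C@H](O[Si](C)(C)C(C)(C)C)C[C@]1(C)COC(C)(C)O1 | intermediate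
11 | (2R,4S)-4-(tert-butyldimethylsilyloxy)-2,6-dimethylhept-6-ene-1,2-diol | C=C(C)C[C@H](O[Si](C)(C)C(C)(C)C)C[C@@](C)(O)CO | intermediate
12 | (2R,4S)-4-(tert-butyldimethylsilyloxy)-2-hydroxy-2,6-dimethylhept-6-enal | C=C(C)C[C@H](O[Si](C)(C)C(C)(C)C)C[C@@](C)(O)C=O | intermediate
13 | methyl bis(2,2,2-trifluoroethyl)phosphonoacetate | COC(=O)CP(=O)(OCC(F)(F)F)OCC(F)(F)F | starting material
14 | methyl (2Z,4R,6S)-6-(tert-butyldimethylsilyloxy)-4-hydroxy-4,8-dimethylnona-2,8-dienoate | C=C(C)C[C@H](O[Si](C)(C)C(C)(C)C)C[C@@](C)(O)/C=C\C(=O)OC | intermediate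
15 | (5R)-5-[(2S)-2-(tert-butyldimethylsilyloxy)-4-methylpent-4-en-1-yl]-5-methylfuran-2(5H)-one | C=C(C)C[C@H](O[Si](C)(C)C(C)(C)C)C[C@@]1(C)OC(=O)C=C1 | intermediate
16 | (3aS,6S,7aR)-6-(tert-butyldimethylsilyloxy)-4,4,7a-trimethylhexahydro-1-benzofuran-2(3H)-one, cis-fused | O=C1C[C@H]2C(C)(C)C[C@H](O[Si](C)(C)C(C)(C)C)C[C@@]2(C)O1 | intermediate
17 | (3R,3aS,6S,7aR)-3-(phenylselanyl) derivative of 16, selenium cis to H-3a | O=C1[C@H]([Se]c2ccccc2)[C@H]2C(C)(C)C[C@H](O[Si](C)(C)C(C)(C)C)C[C@@]2(C)O1 | intermediate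
18 | Se-oxide of 17 | O=C1[C@H]([Se](=O)c2ccccc2)[C@H]2C(C)(C)C[C@H](O[Si](C)(C)C(C)(C)C)C[C@@]2(C)O1 | intermediate
19 | (6S,7aR)-6-(tert-butyldimethylsilyloxy)-4,4,7a-trimethyl-5,6,7,7a-tetrahydro-1-benzofuran-2(4H)-one | O=C1C=C2C(C)(C)C[C@H](O[Si](C)(C)C(C)(C)C)C[C@@]2(C)O1 | intermediate
20 | diisobutylaluminium lactolate of 19 | CC(C)C[Al](CC(C)C)OC1C=C2C(C)(C)C[C@H](O[Si](C)(C)C(C)(C)C)C[C@@]2(C)O1 | intermediate
21 | (6S,7aR)-6-(tert-butyldimethylsilyloxy)-4,4,7a-trimethyl-2,4,5,6,7,7a-hexahydro-1-benzofuran-2-yl acetate | CC(=O)OC1C=C2C(C)(C)C[C@H](O[Si](C)(C)C(C)(C)C)C[C@@]2(C)O1 | intermediate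
22 | ethyl but-2-ynoate | CC#CC(=O)OCC | starting material
23 | bis(pinacolato)diboron | CC1(C)OB(OC1(C)C)B1OC(C)(C)C(C)(C)O1 | starting material
24 | ethyl (2Z)-3-(4,4,5,5-tetramethyl-1,3,2-dioxaborolan-2-yl)but-2-enoate | CCOC(=O)/C=C(\C)B1OC(C)(C)C(C)(C)O1 | intermediate
25 | diisobutylaluminium (2Z)-3-(pinacolboryl)but-2-en-1-olate | CC(C)C[Al](CC(C)C)OC/C=C(\C)B1OC(C)(C)C(C)(C)O1 | intermediate
26 | (2Z)-3-(4,4,5,5-tetramethyl-1,3,2-dioxaborolan-2-yl)but-2-en-1-yl acetate | CC(=O)OC/C=C(\C)B1OC(C)(C)C(C)(C)O1 | intermediate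
27 | potassium [(2Z)-4-acetoxybut-2-en-2-yl]trifluoroborate | [K+].CC(=O)OC/C=C(\C)[B-](F)(F)F | intermediate
28 | (2E)-3-[(2R,6S,7aR)-6-(tert-butyldimethylsilyloxy)-4,4,7a-trimethyl-2,4,5,6,7,7a-hexahydro-1-benzofuran-2-yl]but-2-en-1-yl acetate | CC(=O)OC/C=C(\C)[C@H]1C=C2C(C)(C)C[C@H](O[Si](C)(C)C(C)(C)C)C[C@@]2(C)O1 | intermediate
29 | (2E)-3-[(2R,6S,7aR)-6-(tert-butyldimethylsilyloxy)-4,4,7a-trimethyl-2,4,5,6,7,7a-hexahydro-1-benzofuran-2-yl]but-2-en-1-ol | OC/C=C(\C)[C@H]1C=C2C(C)(C)C[C@H](O[Si](C)(C)C(C)(C)C)C[C@@]2(C)O1 | intermediate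
30 | allylic bromide from 29 | BrC/C=C(\C)[C@H]1C=C2C(C)(C)C[C@H](O[Si](C)(C)C(C)(C)C)C[C@@]2(C)O1 | intermediate
31 | triphenylphosphonium bromide from 30 | [Br-].c1ccccc1[P+](c1ccccc1)(c1ccccc1)C/C=C(\C)[C@H]1C=C2C(C)(C)C[C@H](O[Si](C)(C)C(C)(C)C)C[C@@]2(C)O1 | intermediate
32 | (4R,6R)-4-hydroxy-2,2,6-trimethylcyclohexanone | O=C1C(C)(C)C[C@H](O)C[C@H]1C | starting material
33 | (4R,6R)-4-(tert-butyldimethylsilyloxy)-2,2,6-trimethylcyclohexanone | O=C1C(C)(C)C[C@H](O[Si](C)(C)C(C)(C)C)C[C@H]1C | intermediate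
34 | (4R)-4-(tert-butyldimethylsilyloxy)-2,6,6-trimethylcyclohex-1-en-1-yl trifluoromethanesulfonate | CC1=C(OS(=O)(=O)C(F)(F)F)C(C)(C)C[C@H](O[Si](C)(C)C(C)(C)C)C1 | intermediate
35 | methyl (4R)-4-(tert-butyldimethylsilyloxy)-2,6,6-trimethylcyclohex-1-ene-1-carboxylate | COC(=O)C1=C(C)C[C@@H](O[Si](C)(C)C(C)(C)C)CC1(C)C | intermediate
36 | [(4R)-4-(tert-butyldimethylsilyloxy)-2,6,6-trimethylcyclohex-1-en-1-yl]methanol | OCC1=C(C)C[C@@H](O[Si](C)(C)C(C)(C)C)CC1(C)C | intermediate
37 | [(1S,4S,6S)-4-(tert-butyldimethylsilyloxy)-2,2,6-trimethyl-7-oxabicyclo[4.1.0]heptan-1-yl]methanol | OC[C@@]12C(C)(C)C[C@H](O[Si](C)(C)C(C)(C)C)C[C@]1(C)O2 | intermediate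
38 | (1S,2R,4S)-4-(tert-butyldimethylsilyloxy)-1-(hydroxymethyl)-2,6,6-trimethylcyclohexane-1,2-diol | OC[C@@]1(O)C(C)(C)C[C@H](O[Si](C)(C)C(C)(C)C)C[C@@]1(C)O | intermediate
39 | (1R,2R,4S)-4-(tert-butyldimethylsilyloxy)-1,2-dihydroxy-2,6,6-trimethylcyclohexane-1-carbaldehyde | O=C[C@@]1(O)C(C)(C)C[C@H](O[Si](C)(C)C(C)(C)C)C[C@@]1(C)O | intermediate
40 | ethyl (2E)-4-(diethoxyphosphoryl)-3-methylbut-2-enoate | CCOC(=O)/C=C(\C)CP(=O)(OCC)OCC | starting material
41 | ethyl (2E,4E)-5-[(1R,2R,4S)-4-(tert-butyldimethylsilyloxy)-1,2-dihydroxy-2,6,6-trimethylcyclohexyl]-3-methylpenta-2,4-dienoate | CCOC(=O)/C=C(C)/C=C/[C@@]1(O)C(C)(C)C[C@H](O[Si](C)(C)C(C)(C)C)C[C@@]1(C)O | intermediate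
42 | (2E,4E)-5-[(1R,2R,4S)-4-(tert-butyldimethylsilyloxy)-1,2-dihydroxy-2,6,6-trimethylcyclohexyl]-3-methylpenta-2,4-dien-1-ol | OC/C=C(C)/C=C/[C@@]1(O)C(C)(C)C[C@H](O[Si](C)(C)C(C)(C)C)C[C@@]1(C)O | intermediate
43 | dienyl bromide from 42 | BrC/C=C(C)/C=C/[C@@]1(O)C(C)(C)C[C@H](O[Si](C)(C)C(C)(C)C)C[C@@]1(C)O | intermediate
44 | triphenylphosphonium bromide from 43 | [Br-].c1ccccc1[P+](c1ccccc1)(c1ccccc1)C/C=C(C)/C=C/[C@@]1(O)C(C)(C)C[C@H](O[Si](C)(C)C(C)(C)C)C[C@@]1(C)O | intermediate
45 | (2E,4E,6E)-2,7-dimethylocta-2,4,6-trienedial | O=C/C(C)=C/C=C/C=C(C)/C=O | starting material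
46 | (2E,4E,6E,8E,10E,12E)-13-[(1R,2R,4S)-4-(tert-butyldimethylsilyloxy)-1,2-dihydroxy-2,6,6-trimethylcyclohexyl]-2,7,11-trimethyltrideca-2,4,6,8,10,12-hexaenal | O=C/C(C)=C/C=C/C=C(C)/C=C/C=C(C)/C=C/[C@@]1(O)C(C)(C)C[C@H](O[Si](C)(C)C(C)(C)C)C[C@@]1(C)O | intermediate
47 | 3,3'-bis-O-(tert-butyldimethylsilyl) ether of 48 | CC(/C=C/C=C(C)/C=C/[C@@]1(O)C(C)(C)C[C@H](O[Si](C)(C)C(C)(C)C)C[C@@]1(C)O)=C\C=C\C=C(C)\C=C\C=C(/C)[C@H]1C=C2C(C)(C)C[C@H](O[Si](C)(C)C(C)(C)C)C[C@@]2(C)O1 | intermediate
48 | (3S,5R,6R,3'S,5'R,8'R)-5',8'-epoxy-5,6,5',8'-tetrahydro-β,β-carotene-3,5,6,3'-tetrol | CC(/C=C/C=C(C)/C=C/[C@@]1(O)C(C)(C)C[C@H](O)C[C@@]1(C)O)=C\C=C\C=C(C)\C=C\C=C(/C)[C@H]1C=C2C(C)(C)C[C@H](O)C[C@@]2(C)O1 | target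

Total step count: 30. Longest linear sequence: 16 (steps 1–11, 15–17, 29, 30).

Steps most likely to fail

Step 9. The tertiary C1' radical may be reduced before it cyclises (net hydrogenation of the alkene), or the butenolide may undergo conjugate reduction. The fallback generates the same radical without a hydride source. Setting out from 15, Mukaiyama hydration (Co(acac)2, PhSiH3, O2) of the 1,1-disubstituted alkene should give the tertiary alcohol F1. Acylation with methyl chlorooxoacetate gives the mixed methyl oxalate F2, and hydrolysis with CsOH gives the caesium oxalate F3. Visible-light photoredox decarboxylation with [Ir(dF(CF3)ppy)2(dtbbpy)]PF6 then releases the C1' radical, which closes the same C1'–C6' bond by a Giese reaction and comes back to the route at 16.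

Step 15. The alkenyl group may enter C8' from the face of the C5' methyl or with poor facial discrimination, and the doubly allylic cation may decompose. The fallback inverts the order of bond formation so that hydride, not carbon, is delivered to the cation. But-2-yn-1-ol is converted by stannylcupration into the (E)-stannane F4, by iodine into the iodo alcohol F5 and by TBSCl into the vinyl iodide F6. Setting out from 19, the lithio derivative of F6 (t-BuLi) adds to the lactone carbonyl to give the lactol F7. Reduction with Et3SiH and BF3·OEt2 gives the C15 bis-silyl ether F8, in which the face that accepts the incoming nucleophile now carries hydrogen. Removal of the primary silyl group (NH4F, MeOH) comes back to the route at 29.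

Step 23. Water may attack C6 as well as C5, the tertiary cation may rearrange, or the silyl ether may be lost under acid. The fallback is a titanium-mediated opening directed by the neighbouring hydroxymethyl group. Setting out from 37, Ti(O-i-Pr)4 and benzoic acid should open the epoxide at C5, the carbon remote from the alcohol, with inversion to give the C5 benzoate F9. K2CO3 in MeOH then cleaves the ester and comes back to the route at 38.

Further compounds
F1 | step 9 | (5R)-5-[(2S)-2-(tert-butyldimethylsilyloxy)-4-hydroxy-4-methylpentyl]-5-methylfuran-2(5H)-one | CC(C)(O)C[C@H](O[Si](C)(C)C(C)(C)C)C[C@@]1(C)OC(=O)C=C1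
F2 | step 9 | methyl oxalate of F1 | COC(=O)C(=O)OC(C)(C)C[C@H](O[Si](C)(C)C(C)(C)C)C[C@@]1(C)OC(=O)C=C1
F3 | step 9 | caesium oxalate of F1 | [Cs+].[O-]C(=O)C(=O)OC(C)(C)C[C@H](O[Si](C)(C)C(C)(C)C)C[C@@]1(C)OC(=O)C=C1
F4 | step 15 | (2E)-3-(tributylstannyl)but-2-en-1-ol | CCCC[Sn](CCCC)(CCCC)/C(C)=C/CO
F5 | step 15 | (2E)-3-iodobut-2-en-1-ol | I/C(C)=C/CO
F6 | step 15 | tert-butyl{[(2E)-3-iodobut-2-en-1-yl]oxy}dimethylsilane | I/C(C)=C/CO[Si](C)(C)C(C)(C)C
F7 | step 15 | (6S,7aR)-2-[(2E)-4-(tert-butyldimethylsilyloxy)but-2-en-2-yl]-6-(tert-butyldimethylsilyloxy)-4,4,7a-trimethyl-2,4,5,6,7,7a-hexahydro-1-benzofuran-2-ol | CC(C)(C)[Si](C)(C)OC/C=C(\C)C1(O)C=C2C(C)(C)C[C@H](O[Si](C)(C)C(C)(C)C)C[C@@]2(C)O1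
F8 | step 15 | tert-butyldimethylsilyl ether of 29 | CC(C)(C)[Si](C)(C)OC/C=C(\C)[C@H]1C=C2C(C)(C)C[C@H](O[Si](C)(C)C(C)(C)C)C[C@@]2(C)O1
F9 | step 23 | C5 benzoate of 38 (ester on the tertiary carbinol bearing the methyl group) | OC[C@@]1(O)C(C)(C)C[C@H](O[Si](C)(C)C(C)(C)C)C[C@@]1(C)OC(=O)c1ccccc1
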